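Ring B, the resorcinol ring shared by the five- and seven-membered rings (B1 bonded to ring-fusion carbon C-8, B2 to the ketone, B3 and B5 oxygenated, B6 bonded to C-9), is built last from open-chain partners. B1–B6 is the former double bond of a chiral cyclopentene, B2 and B5 are the diazomethyl and carbonyl carbons of a diazoketone on it, and B3–B4 come from ethoxyacetylene. One photochemical operation forms four C–C bonds and the arene with meta oxygens, leaving B2 as CH for ring-closing acylation by the ring-A carboxyl. The precursor is a 1-(diazoacetyl)cyclopentene already carrying C-8, C-9, C-10 and the C-7 diarylmethine, with ring A as a methyl benzoate.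

Key step: step 9

Labels: C-7 is the CH(4-hydroxyphenyl) of the seven-membered ring, C-8 the CH common to both carbocycles, C-10 the CH(4-hydroxyphenyl) and C-9 the CH(3,5-dihydroxyphenyl) of the five-membered ring; ring A is the resorcinol ring bonded to C-7 and the ketone; the target is 7S,8R,9S,10S with the three indane substituents all-trans.

Assumption: the enantiopure silyloxy enone 4 and both aryl Grignard solutions (5, 8) are purchased.

Design points:
- The conjugated diazoketone is made by diazo transfer to a methyl enone, because diazomethane can add across the double bond of an enoyl chloride.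
- C-7 is set by conjugate arylation of an arylidene ketone under control of the neighbouring ring centre; an intermolecular Friedel–Crafts alkylation of a β-hydroxy ketone would dehydrate and give no stereocontrol.
- Ring B leaves the key step with two aromatic CH (B2 and B4); only B2 is within reach of the ring-A carboxyl.
- The new phenol is capped as its ethyl ether before the acylation.

Step 1
Reactants: 1 methyl 3,5-dimethoxybenzoate
Product: 3 methyl 2-formyl-3,5-dimethoxybenzoate, via iminium chloride 2 (not isolated)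
Conditions: POCl3, DMF, 0 → 80 °C; then H2O, 0 °C → rt
Reagents that add atoms: N,N-dimethylformamide CN(C)C=O; water O
Why: Vilsmeier–Haack formylation, in which the chloroiminium ion should attack C-2 (para to one methoxy, ortho to the other, less crowded than C-4 between the two methoxy groups) and the aryl iminium salt is hydrolysed to the aldehyde; no stereocentre is formed.

Step 2
Reactants: 4 (S)-4-(tert-butyldimethylsilyloxy)cyclopent-2-en-1-one; 5 3,5-dimethoxyphenylmagnesium chloride
Product: 7 (S)-4-(3,5-dimethoxyphenyl)cyclopent-2-en-1-one, via silyloxy ketone 6 (not isolated)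
Conditions: CuBr·SMe2 (10 mol%), THF, −78 → −40 °C; aq. NH4Cl; then DBU, CH2Cl2, 0 °C, short contact
Reagents that add atoms: none
Why: Copper-catalysed conjugate addition of the aryl Grignard should occur anti to the silyloxy group and set the aryl-bearing centre (future C-9), and E1cB loss of silanolate across the other α-carbon then relocates the enone without touching that centre, the base contact being kept cold and short because the γ-hydrogen is benzylic.

Step 3
Reactants: 7 (S)-4-(3,5-dimethoxyphenyl)cyclopent-2-en-1-one; 8 4-methoxyphenylmagnesium bromide; 3 methyl 2-formyl-3,5-dimethoxybenzoate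
Product: 11 3-[(1R,2R,3S)-3-(3,5-dimethoxyphenyl)-2-(4-methoxyphenyl)-5-oxocyclopentyl]-4,6-dimethoxy-2-benzofuran-1(3H)-one (both lactone epimers), via magnesium enolate 9 (not isolated), via magnesium aldolate 10 (not isolated)
Conditions: 8 (1.1 equiv), CuBr·SMe2 (10 mol%), THF, −78 °C; then 3 (1.5 equiv), −78 °C → rt; aq. NH4Cl
Reagents that add atoms: none
Why: Three-component conjugate addition–aldol reaction in which the aryl group should add anti to the C-4 aryl (trans-3,4, future C-10), the regiodefined enolate is captured at C-2 by the aldehyde anti to the new aryl, and the aldolate closes onto the ortho ester to a phthalide, which makes the aldol irreversible; the lactone carbon forms as both epimers and is flattened in step 4.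

Step 4
Reactants: 11 phthalide from step 3
Product: 13 methyl 2-{(E)-[(2S,3S)-3-(3,5-dimethoxyphenyl)-2-(4-methoxyphenyl)-5-oxocyclopentylidene]methyl}-3,5-dimethoxybenzoate, via cesium carboxylate 12 (not isolated)
Conditions: Cs2CO3, DMF, rt; then MeI, rt
Reagents that add atoms: iodomethane CI
Why: E1cB opening of the β-acyloxy ketone (retro-oxa-Michael) should give the conjugated carboxylate with the aryl trans to the carbonyl under reversible conditions, and SN2 O-methylation then fixes it as the (E)-enone ester, the two ring stereocentres not being acidic.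

Step 5
Reactants: 13 (E)-enone ester from step 4; 8 4-methoxyphenylmagnesium bromide
Product: 15 methyl 2-{(S)-[(1R,2R,3S)-3-(3,5-dimethoxyphenyl)-2-(4-methoxyphenyl)-5-oxocyclopentyl](4-methoxyphenyl)methyl}-3,5-dimethoxybenzoate, via silyl enol ether 14 (not isolated)
Conditions: CuBr·SMe2 (20 mol%), Me3SiCl, THF, −78 → −30 °C; then K2CO3 (cat.), MeOH, 0 °C → rt
Reagents that add atoms: none
Why: Me3SiCl-accelerated copper-catalysed 1,4-addition in which A(1,3) strain with the ring-A aryl turns the neighbouring ring aryl pseudoaxial, so the anisyl group should reach the exocyclic β-carbon from the opposite face and, with the (E) geometry, give (S)-C-7, while methanolysis of the silyl enol ether under carbonate equilibrates C-8 to the all-trans ketone.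

Step 6
Reactants: 15 ketone from step 5
Product: 17 enol triflate of 15 toward the ring CH2 (methyl 2-{[4-(3,5-dimethoxyphenyl)-5-(4-methoxyphenyl)-2-(trifluoromethylsulfonyloxy)cyclopent-2-en-1-yl](4-methoxyphenyl)methyl}-3,5-dimethoxybenzoate; stereocentres as in 15), via potassium enolate 16 (not isolated)
Conditions: KN(SiMe3)2, THF, −78 °C; then PhNTf2, −78 → 0 °C; 1 M HCl wash
Reagents that add atoms: N-phenylbis(trifluoromethanesulfonimide) O=S(=O)(N(c1ccccc1)S(=O)(=O)C(F)(F)F)C(F)(F)F
Why: Kinetic deprotonation by the bulky amide should occur at the α-CH2 and not at the congested α-CH (C-8), and O-sulfonylation of that enolate gives the less substituted enol triflate without touching a stereocentre.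

Step 7
Reactants: 17 enol triflate; 18 tributyl(1-ethoxyvinyl)stannane
Product: 20 methyl enone (2-acetyl analogue of 17: acetyl in place of the triflyloxy group; stereocentres as in 15), via ethoxydiene 19 (not isolated)
Conditions: Pd(PPh3)4 (5 mol%), LiCl, THF, 65 °C; then 1 M HCl, THF, rt
Reagents that add atoms: water O
Why: Stille coupling (oxidative addition of the alkenyl triflate to zerovalent palladium, chloride-assisted transmetalation, reductive elimination) should give the 2-ethoxydiene, whose enol ether is hydrolysed by dilute acid to the acetyl group.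

Step 8
Reactants: 20 methyl enone
Product: 23 cyclopentenyl diazomethyl ketone (diazoacetyl in place of acetyl; stereocentres as in 15), via lithium enolate 21 (not isolated), via trifluoroacetyl diketone 22 (not isolated)
Conditions: LiN(SiMe3)2, THF, −78 °C; CF3CO2CH2CF3; aq. HCl; then MsN3, Et3N, H2O, MeCN, rt
Reagents that add atoms: methanesulfonyl azide CS(=O)(=O)N=[N+]=[N-]
Why: Detrifluoroacetylative (Regitz-type) diazo transfer, in which the kinetic enolate of the methyl group is C-trifluoroacetylated and the activated diketone accepts the diazo group from the sulfonyl azide with loss of the trifluoroacetyl group, so the conjugated alkene never meets diazomethane.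

Step 9
Reactants: 23 cyclopentenyl diazomethyl ketone; 24 ethoxyacetylene
Product: 29 methyl 2-{(S)-[(1R,2S,3S)-3-(3,5-dimethoxyphenyl)-6-ethoxy-4-hydroxy-2-(4-methoxyphenyl)-2,3-dihydro-1H-inden-1-yl](4-methoxyphenyl)methyl}-3,5-dimethoxybenzoate, via vinylketene 25 (not isolated), via cyclobutenone 26 (not isolated), via dienylketene 27 (not isolated), via cyclohexadienone 28 (not isolated)
Conditions: 24 (4 equiv), hν (300 nm), degassed ClCH2CH2Cl, rt; then 80 °C
Reagents that add atoms: none
Why: Danheiser benzannulation in its diazoketone form: light expels N2 with 1,2-shift of the cyclopentenyl group (Wolff rearrangement) to the vinylketene, which adds the ynol ether in a (2+2) cycloaddition, the nucleophilic CH terminus of ethoxyacetylene bonding to the ketene carbonyl carbon. Heating opens the cyclobutenone by 4π electrocyclic cleavage to the dienylketene, and ring B closes by 6π electrocyclisation of the ketene carbon onto the former cyclopentene CH (B5–B6 bond) to a cyclohexadienone that tautomerises to the phenol. The closest known reaction type is the same photo-Wolff benzannulation of 1-acylcycloalkene diazoketones with alkoxy- and silyloxyalkynes, which gives resorcinol monoethers. No stereocentre is created, and C-7 to C-10 should survive because the medium is neutral and none of them lies in the reacting π system, the hydrogen on the transient sp3 B6 being lost on aromatisation. The selectivity needed is regiochemical (ethoxy on B3, hydroxyl on B5, CH at B2 and B4); it is secured by the polarisation of the ynol ether and by the fact that only the cyclopentene CH can close the six-membered ring. Irradiation near 300 nm is absorbed by the diazoketone rather than the alkoxyarenes, and excess alkyne should outrun ketene dimerisation.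

Step 10
Reactants: 29 indane phenol
Product: 30 methyl 2-{(S)-[(1R,2S,3S)-3-(3,5-dimethoxyphenyl)-4,6-diethoxy-2-(4-methoxyphenyl)-2,3-dihydro-1H-inden-1-yl](4-methoxyphenyl)methyl}-3,5-dimethoxybenzoate
Conditions: EtI, K2CO3, DMF, 50 °C
Reagents that add atoms: iodoethane CCI
Why: Williamson ether synthesis, in which the hindered B5 phenoxide is O-ethylated so that ring B enters the acylation as a dialkoxyarene and cannot be O-acylated.

Step 11
Reactants: 30 diethoxy ester
Product: 31 2-{(S)-[(1R,2S,3S)-3-(3,5-dimethoxyphenyl)-4,6-diethoxy-2-(4-methoxyphenyl)-2,3-dihydro-1H-inden-1-yl](4-methoxyphenyl)methyl}-3,5-dimethoxybenzoic acid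
Conditions: LiOH, THF/MeOH/H2O, 60 °C; then 1 M HCl
Reagents that add atoms: lithium hydroxide [Li+].[OH-]
Why: Saponification (acyl–oxygen cleavage by hydroxide) of the aryl methyl ester should free the ring-A carboxylic acid, the ethers and the non-enolisable methine centres being inert to base.

Step 12
Reactants: 31 carboxylic acid
Product: 33 hexa-O-methyl-B3,B5-di-O-ethyl ether of the target (seven-membered diaryl ketone closed), via mixed anhydride 32 (not isolated)
Conditions: (CF3CO)2O, CH2Cl2 (0.01 M), 0 °C → rt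
Reagents that add atoms: none
Why: Intramolecular Friedel–Crafts acylation through the mixed trifluoroacetic anhydride, in which B2 (ortho to one ethoxy, para to the other) is the only activated carbon within reach of the tethered acyl group, so the seven-membered ketone should close as in a dibenzosuberone synthesis while the unactivated position of the C-7 anisyl ring (six-membered anthrone closure) stays untouched under these mild conditions.

Step 13
Reactants: 33 octa-O-alkyl ketone
Product: 34 CNP0116600.1 (7S,8R,9S,10S)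
Conditions: BBr3 (excess), CH2Cl2, −78 °C → rt; then H2O, 0 °C
Reagents that add atoms: none
Why: Global Lewis-acid ether cleavage, in which BBr3 coordinates each aryl ether oxygen, bromide removes the methyl or ethyl group by SN2 at carbon and the aryl borates are hydrolysed on work-up to the eight phenols, the four methine centres having no pathway to epimerise.

Compound list
1 | methyl 3,5-dimethoxybenzoate | COC(=O)c1cc(OC)cc(OC)c1 | starting material
2 | N-[2-(methoxycarbonyl)-4,6-dimethoxybenzylidene]-N-methylmethanaminium chloride | COC(=O)c1cc(OC)cc(OC)c1C=[N+](C)C.[Cl-] | intermediate (not isolated)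
3 | methyl 2-formyl-3,5-dimethoxybenzoate | COC(=O)c1cc(OC)cc(OC)c1C=O | intermediate
4 | (S)-4-(tert-butyldimethylsilyloxy)cyclopent-2-en-1-one | O=C1C=C[C@@H](O[Si](C)(C)C(C)(C)C)C1 | starting material
5 | 3,5-dimethoxyphenylmagnesium chloride | COc1cc(OC)cc([Mg]Cl)c1 | starting material
6 | (3R,4S)-4-(tert-butyldimethylsilyloxy)-3-(3,5-dimethoxyphenyl)cyclopentan-1-one (trans) | O=C1C[C@H](c2cc(OC)cc(OC)c2)[C@@H](O[Si](C)(C)C(C)(C)C)C1 | intermediate (not isolated)
7 | (S)-4-(3,5-dimethoxyphenyl)cyclopent-2-en-1-one | O=C1C=C[C@@H](c2cc(OC)cc(OC)c2)C1 | intermediate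
8 | 4-methoxyphenylmagnesium bromide | COc1ccc([Mg]Br)cc1 | starting material
9 | bromomagnesium enolate (C1=C2) of trans-4-(3,5-dimethoxyphenyl)-3-(4-methoxyphenyl)cyclopentanone | Br[Mg]OC1=C[C@H](c2ccc(OC)cc2)[C@@H](c2cc(OC)cc(OC)c2)C1 | intermediate (not isolated)
10 | bromomagnesium aldolate: methyl 2-{(bromomagnesiooxy)[2,3-trans-3,4-trans-3-(3,5-dimethoxyphenyl)-2-(4-methoxyphenyl)-5-oxocyclopentyl]methyl}-3,5-dimethoxybenzoate, both carbinol epimers | O=C1[C@@H](C(O[Mg]Br)c2c(OC)cc(OC)cc2C(=O)OC)[C@H](c2ccc(OC)cc2)[C@@H](c2cc(OC)cc(OC)c2)C1 | intermediate (not isolated)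
11 | 3-[(1R,2R,3S)-3-(3,5-dimethoxyphenyl)-2-(4-methoxyphenyl)-5-oxocyclopentyl]-4,6-dimethoxy-2-benzofuran-1(3H)-one, both epimers at lactone C-3 | O=C1[C@@H](C2OC(=O)c3cc(OC)cc(OC)c32)[C@H](c2ccc(OC)cc2)[C@@H](c2cc(OC)cc(OC)c2)C1 | intermediate
12 | cesium 2-{(E)-[(2S,3S)-3-(3,5-dimethoxyphenyl)-2-(4-methoxyphenyl)-5-oxocyclopentylidene]methyl}-3,5-dimethoxybenzoate | O=C1/C(=C/c2c(OC)cc(OC)cc2C(=O)[O-])[C@H](c2ccc(OC)cc2)[C@@H](c2cc(OC)cc(OC)c2)C1.[Cs+] | intermediate (not isolated)
13 | methyl 2-{(E)-[(2S,3S)-3-(3,5-dimethoxyphenyl)-2-(4-methoxyphenyl)-5-oxocyclopentylidene]methyl}-3,5-dimethoxybenzoate | O=C1/C(=C/c2c(OC)cc(OC)cc2C(=O)OC)[C@H](c2ccc(OC)cc2)[C@@H](c2cc(OC)cc(OC)c2)C1 | intermediate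
14 | trimethylsilyl enol ether of 15 (enol double bond between the carbonyl carbon and C-8; C-7 R) | C[Si](C)(C)OC1=C([C@@H](c2ccc(OC)cc2)c2c(OC)cc(OC)cc2C(=O)OC)[C@H](c2ccc(OC)cc2)[C@@H](c2cc(OC)cc(OC)c2)C1 | intermediate (not isolated)
15 | methyl 2-{(S)-[(1R,2R,3S)-3-(3,5-dimethoxyphenyl)-2-(4-methoxyphenyl)-5-oxocyclopentyl](4-methoxyphenyl)methyl}-3,5-dimethoxybenzoate | O=C1[C@@H]([C@@H](c2ccc(OC)cc2)c2c(OC)cc(OC)cc2C(=O)OC)[C@H](c2ccc(OC)cc2)[C@@H](c2cc(OC)cc(OC)c2)C1 | intermediate
16 | potassium enolate of 15 toward the ring CH2 | [K+].[O-]C1=C[C@H](c2cc(OC)cc(OC)c2)[C@@H](c2ccc(OC)cc2)[C@@H]1[C@@H](c1ccc(OC)cc1)c1c(OC)cc(OC)cc1C(=O)OC | intermediate (not isolated)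
17 | enol triflate: methyl 2-{[4-(3,5-dimethoxyphenyl)-5-(4-methoxyphenyl)-2-(trifluoromethylsulfonyloxy)cyclopent-2-en-1-yl](4-methoxyphenyl)methyl}-3,5-dimethoxybenzoate, ring substituents all-trans, stereocentres as in 15 | FC(F)(F)S(=O)(=O)OC1=C[C@H](c2cc(OC)cc(OC)c2)[C@@H](c2ccc(OC)cc2)[C@@H]1[C@@H](c1ccc(OC)cc1)c1c(OC)cc(OC)cc1C(=O)OC | intermediate
18 | tributyl(1-ethoxyvinyl)stannane | CCCC[Sn](CCCC)(CCCC)C(=C)OCC | starting material
19 | 2-(1-ethoxyvinyl)cyclopentene analogue of 17 (1-ethoxyvinyl in place of triflyloxy) | CCOC(=C)C1=C[C@H](c2cc(OC)cc(OC)c2)[C@@H](c2ccc(OC)cc2)[C@@H]1[C@@H](c1ccc(OC)cc1)c1c(OC)cc(OC)cc1C(=O)OC | intermediate (not isolated)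
20 | methyl enone: methyl 2-{[2-acetyl-4-(3,5-dimethoxyphenyl)-5-(4-methoxyphenyl)cyclopent-2-en-1-yl](4-methoxyphenyl)methyl}-3,5-dimethoxybenzoate, stereocentres as in 15 | CC(=O)C1=C[C@H](c2cc(OC)cc(OC)c2)[C@@H](c2ccc(OC)cc2)[C@@H]1[C@@H](c1ccc(OC)cc1)c1c(OC)cc(OC)cc1C(=O)OC | intermediate
21 | lithium enolate of 20 at the acetyl methyl group | [Li+].[O-]C(=C)C1=C[C@H](c2cc(OC)cc(OC)c2)[C@@H](c2ccc(OC)cc2)[C@@H]1[C@@H](c1ccc(OC)cc1)c1c(OC)cc(OC)cc1C(=O)OC | intermediate (not isolated)
22 | 4,4,4-trifluoro-1,3-dioxobutyl analogue of 20 (trifluoroacetylated at the acetyl methyl group) | FC(F)(F)C(=O)CC(=O)C1=C[C@H](c2cc(OC)cc(OC)c2)[C@@H](c2ccc(OC)cc2)[C@@H]1[C@@H](c1ccc(OC)cc1)c1c(OC)cc(OC)cc1C(=O)OC | intermediate (not isolated)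
23 | cyclopentenyl diazomethyl ketone: methyl 2-{[2-(diazoacetyl)-4-(3,5-dimethoxyphenyl)-5-(4-methoxyphenyl)cyclopent-2-en-1-yl](4-methoxyphenyl)methyl}-3,5-dimethoxybenzoate, stereocentres as in 15 | [N-]=[N+]=CC(=O)C1=C[C@H](c2cc(OC)cc(OC)c2)[C@@H](c2ccc(OC)cc2)[C@@H]1[C@@H](c1ccc(OC)cc1)c1c(OC)cc(OC)cc1C(=O)OC | intermediate
24 | ethoxyacetylene | C#COCC | starting material
25 | (cyclopent-1-enyl)ketene from Wolff rearrangement of 23 | O=C=CC1=C[C@H](c2cc(OC)cc(OC)c2)[C@@H](c2ccc(OC)cc2)[C@@H]1[C@@H](c1ccc(OC)cc1)c1c(OC)cc(OC)cc1C(=O)OC | intermediate (not isolated)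
26 | 3-ethoxy-4-(cyclopent-1-enyl)cyclobut-2-en-1-one, both epimers at the cyclobutenone sp3 carbon | CCOC1=CC(=O)C1C1=C[C@H](c2cc(OC)cc(OC)c2)[C@@H](c2ccc(OC)cc2)[C@@H]1[C@@H](c1ccc(OC)cc1)c1c(OC)cc(OC)cc1C(=O)OC | intermediate (not isolated)
27 | 3-ethoxy-4-(cyclopent-1-enyl)buta-1,3-dien-1-one (dienylketene) | O=C=CC(OCC)=CC1=C[C@H](c2cc(OC)cc(OC)c2)[C@@H](c2ccc(OC)cc2)[C@@H]1[C@@H](c1ccc(OC)cc1)c1c(OC)cc(OC)cc1C(=O)OC | intermediate (not isolated)
28 | ring-B cyclohexa-2,4-dienone tautomer of 29 (B6 sp3, B5 carbonyl) | O=C1C=C(OCC)C=C2C1[C@H](c1cc(OC)cc(OC)c1)[C@@H](c1ccc(OC)cc1)[C@@H]2[C@@H](c1ccc(OC)cc1)c1c(OC)cc(OC)cc1C(=O)OC | intermediate (not isolated)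
29 | methyl 2-{(S)-[(1R,2S,3S)-3-(3,5-dimethoxyphenyl)-6-ethoxy-4-hydroxy-2-(4-methoxyphenyl)-2,3-dihydro-1H-inden-1-yl](4-methoxyphenyl)methyl}-3,5-dimethoxybenzoate | COC(=O)c1cc(OC)cc(OC)c1[C@H](c1ccc(OC)cc1)[C@@H]1c2cc(OCC)cc(O)c2[C@H](c2cc(OC)cc(OC)c2)[C@H]1c1ccc(OC)cc1 | intermediate
30 | methyl 2-{(S)-[(1R,2S,3S)-3-(3,5-dimethoxyphenyl)-4,6-diethoxy-2-(4-methoxyphenyl)-2,3-dihydro-1H-inden-1-yl](4-methoxyphenyl)methyl}-3,5-dimethoxybenzoate | COC(=O)c1cc(OC)cc(OC)c1[C@H](c1ccc(OC)cc1)[C@@H]1c2cc(OCC)cc(OCC)c2[C@H](c2cc(OC)cc(OC)c2)[C@H]1c1ccc(OC)cc1 | intermediate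
31 | 2-{(S)-[(1R,2S,3S)-3-(3,5-dimethoxyphenyl)-4,6-diethoxy-2-(4-methoxyphenyl)-2,3-dihydro-1H-inden-1-yl](4-methoxyphenyl)methyl}-3,5-dimethoxybenzoic acid | OC(=O)c1cc(OC)cc(OC)c1[C@H](c1ccc(OC)cc1)[C@@H]1c2cc(OCC)cc(OCC)c2[C@H](c2cc(OC)cc(OC)c2)[C@H]1c1ccc(OC)cc1 | intermediate
32 | mixed trifluoroacetic anhydride of 31 | FC(F)(F)C(=O)OC(=O)c1cc(OC)cc(OC)c1[C@H](c1ccc(OC)cc1)[C@@H]1c2cc(OCC)cc(OCC)c2[C@H](c2cc(OC)cc(OC)c2)[C@H]1c1ccc(OC)cc1 | intermediate (not isolated)
33 | (7S,8R,9S,10S) octa-O-alkyl ether of the target: six methyl ethers, ethyl ethers on B3 and B5 | O=C1c2cc(OC)cc(OC)c2[C@H](c2ccc(OC)cc2)[C@@H]2c3c1c(OCC)cc(OCC)c3[C@H](c1cc(OC)cc(OC)c1)[C@H]2c1ccc(OC)cc1 | intermediate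
34 | CNP0116600.1, (7S,8R,9S,10S) | O=C1c2cc(O)cc(O)c2[C@H](c2ccc(O)cc2)[C@@H]2c3c1c(O)cc(O)c3[C@H](c1cc(O)cc(O)c1)[C@H]2c1ccc(O)cc1 | target

Total step count: 13. Longest linear sequence: 12 steps (steps 2–13, from 4 to 34; step 1 is a one-step branch that joins at step 3).

Steps most likely to fail

Step 9. The five alkoxyarene chromophores may compete for light, and the hindered ketene may dimerise or acylate the product phenol faster than it adds the ynol ether. The fallback avoids photochemistry and ketenes and builds ring B by polyketide-type aldol aromatisation; it sets out from ketone 15 and comes back at diethoxy ester 30. Soft enolisation (MgBr2·OEt2, i-Pr2NEt, 1-acetylbenzotriazole, CH2Cl2) should acetylate the unhindered α-CH2 to give the β-diketone F1. Its dianion (LiN(i-Pr)2, THF, −78 → 0 °C) is acylated at the terminal methyl group by N-methoxy-N-methylacetamide to give the 1,3,5-triketone F2. NaOMe in MeOH at 50 °C should then close the terminal methyl ketone onto the ring carbonyl, and dehydration and enolisation give the indane-4,6-diol F3 with free hydroxyls on B3 and B5. Ethylation of both hydroxyls (EtI, K2CO3, DMF) delivers 30.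

Step 5. Facial discrimination at the exocyclic β-carbon may be poor, or addition may stall because that carbon is flanked by a di-ortho-substituted aryl group and the neighbouring ring aryl, leaving 1,2-addition to compete. The fallback replaces substrate control by catalyst control; it sets out from enone 13 and comes back at ketone 15. It is a Hayashi–Miyaura arylation with 4-methoxyphenylboronic acid, [RhCl(C2H4)2]2, a C2-symmetric chiral bicyclo[2.2.2]octadiene ligand (the antipode that reinforces the substrate bias toward (S)-C-7), KOH, dioxane/H2O, 50 °C. The aqueous base protonates the rhodium enolate and equilibrates C-8, so 15 is reached directly and no new compound arises (F0).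

Step 3. Proton transfer between the magnesium enolate and the products, or slow capture of the crowded, electron-rich aldehyde, may scramble the enolate regiochemistry or return only the conjugate adduct. The fallback separates the two bond formations; it sets out from enone 7 and comes back at phthalide 11. The copper-catalysed addition of 8 is run in the presence of Me3SiCl and the regiodefined trimethylsilyl enol ether F4 is isolated. A Mukaiyama aldol addition to aldehyde 3 activated by TiCl4 (CH2Cl2, −78 °C), followed by warming with aqueous acid to close the lactone, should give 11.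

Further compounds
F1 | step 9 | methyl 2-{(S)-[4-acetyl-3-(3,5-dimethoxyphenyl)-2-(4-methoxyphenyl)-5-oxocyclopentyl](4-methoxyphenyl)methyl}-3,5-dimethoxybenzoate (β-diketone, other centres as in 15) | O=C1[C@@H]([C@@H](c2ccc(OC)cc2)c2c(OC)cc(OC)cc2C(=O)OC)[C@H](c2ccc(OC)cc2)[C@@H](c2cc(OC)cc(OC)c2)C1C(C)=O
F2 | step 9 | methyl 2-{(S)-[3-(3,5-dimethoxyphenyl)-2-(4-methoxyphenyl)-5-oxo-4-(3-oxobutanoyl)cyclopentyl](4-methoxyphenyl)methyl}-3,5-dimethoxybenzoate (1,3,5-triketone) | O=C1[C@@H]([C@@H](c2ccc(OC)cc2)c2c(OC)cc(OC)cc2C(=O)OC)[C@H](c2ccc(OC)cc2)[C@@H](c2cc(OC)cc(OC)c2)C1C(=O)CC(C)=O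
F3 | step 9 | methyl 2-{(S)-[(1R,2S,3S)-3-(3,5-dimethoxyphenyl)-4,6-dihydroxy-2-(4-methoxyphenyl)-2,3-dihydro-1H-inden-1-yl](4-methoxyphenyl)methyl}-3,5-dimethoxybenzoate | COC(=O)c1cc(OC)cc(OC)c1[C@H](c1ccc(OC)cc1)[C@@H]1c2cc(O)cc(O)c2[C@H](c2cc(OC)cc(OC)c2)[C@H]1c1ccc(OC)cc1
F0 | step 5 | none | none
F4 | step 3 | trimethylsilyl enol ether (C1=C2) of trans-4-(3,5-dimethoxyphenyl)-3-(4-methoxyphenyl)cyclopentanone | C[Si](C)(C)OC1=C[C@H](c2ccc(OC)cc2)[C@@H](c2cc(OC)cc(OC)c2)C1
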